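Carbons are numbered along the chain from the lactone carbonyl C1 to the oxirane methyl C24. Everything rests on the oxolane ring (ring O, C14, C15, C16, C17): its O–C17–C16 segment is read as a terminal epoxide and C15–C14 as an acetate unit. In one operation dilithioacetate opens the epoxide at C16 (bond C15–C16) and the freed C17 oxygen acylates C14 (bond O–C14). The resulting oxolan-2-one already holds the ring oxygen and all four ring carbons; C17 then directs the oxygenation of C15 and the hydride delivery to C14. The precursor is a small C16–C19 epoxide and acetic acid.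

Key step: step 6

Abbreviations: TBS = tert-butyldimethylsilyl, TES = triethylsilyl, TMS = trimethylsilyl, DMP = 1,1,1-triacetoxy-1,1-dihydro-1,2-benziodoxol-3(1H)-one, TRIP = 3,3'-bis(2,4,6-triisopropylphenyl)-1,1'-binaphthyl-2,2'-diyl hydrogen phosphate.

Assumption: in step 11 the (R)-configured phosphoric acid is taken to give the (3R)-alcohol by analogy with aryl and alkenyl aldehydes; the mirror-image acid serves if the sense is the opposite.

Step 1
Reactants: 1 methyl (2S)-3-hydroxy-2-methylpropanoate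
Product: 2 methyl (2S)-2-methyl-3-(TBS-oxy)propanoate
Conditions: TBSCl, imidazole, DMF, rt
Reagents that add atoms: tert-butyl(chloro)dimethylsilane, CC(C)(C)[Si](C)(C)Cl
Why: Silyl ether formation on the primary alcohol is a standard protection that leaves the C18 stereocentre, taken from the chiral pool, untouched.

Step 2
Reactants: 2 methyl (2S)-2-methyl-3-(TBS-oxy)propanoate
Product: 3 (2S)-2-methyl-3-(TBS-oxy)propanal
Conditions: DIBAL-H, CH2Cl2, −78 °C; aq. potassium sodium tartrate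
Reagents that add atoms: none
Why: Partial reduction of the ester stops at the aldehyde because the tetrahedral aluminium hemiacetal is stable at −78 °C, and cold handling limits epimerisation of the α-centre.

Step 3
Reactants: 3 (2S)-2-methyl-3-(TBS-oxy)propanal
Product: 4 (2R)-2-methylbut-3-en-1-yl TBS ether
Conditions: Ph3PCH3Br, KHMDS, THF, −78 to 0 °C
Reagents that add atoms: methyltriphenylphosphonium bromide, C[P+](c1ccccc1)(c1ccccc1)c1ccccc1.[Br-]
Why: Wittig methylenation with the non-stabilised ylide turns the aldehyde into the terminal alkene C16=C17 without touching C18.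

Step 4
Reactants: 4 (2R)-2-methylbut-3-en-1-yl TBS ether
Product: 5 (2S)-2-[(2RS)-oxiran-2-yl]propyl TBS ether (both C17 epimers)
Conditions: mCPBA, NaHCO3, CH2Cl2, 0 °C to rt
Reagents that add atoms: 3-chloroperoxybenzoic acid, OOC(=O)c1cccc(Cl)c1
Why: Prilezhaev epoxidation of the monosubstituted alkene should give both C17 epimers because the adjacent C18 centre exerts little facial control.

Step 5
Reactants: 5 (2S)-2-[(2RS)-oxiran-2-yl]propyl TBS ether
Product: 6 (2S)-2-[(2S)-oxiran-2-yl]propyl TBS ether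
Conditions: (S,S)-(salen)Co(OAc) (cat., trivalent cobalt), H2O (0.55 equiv), THF, 0 °C to rt
Reagents that add atoms: none
Why: Hydrolytic kinetic resolution: the (S,S)-catalyst should hydrolyse the (2R)-oxirane epimer selectively, so the (2S)-oxirane is recovered with catalyst-controlled configuration at C17 and the diol is removed by chromatography.

Step 6
Reactants: 6 (2S)-2-[(2S)-oxiran-2-yl]propyl TBS ether; 7 acetic acid
Product: 10 (5R)-5-[(2S)-1-(TBS-oxy)propan-2-yl]oxolan-2-one, via dilithioacetate 8 (not isolated), via dilithium oxido carboxylate 9 (not isolated)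
Conditions: 7, LDA (2.1 equiv), THF, 0 °C; then 6, DME, 55 °C; then 1 M HCl to pH 3 at 0 °C, PPTS (cat.), PhMe, 40 °C
Reagents that add atoms: none
Why: Dilithioacetate 8 attacks the terminal carbon C16 of the epoxide in an SN2 opening, which makes the C15–C16 bond and frees the C17 alkoxide of 9; on acidification the C17 hydroxyl adds to the carboxyl carbon C14 and water is lost, which makes the O–C14 bond. The closest known reaction type is the lactone annulation of epoxides with carboxylic acid dianions or malonates. The oxolane ring is closed in its 2-oxo form by a 5-exo-trig acyl substitution. No new stereocentre is formed: C17 keeps the configuration fixed in step 5 because the nucleophile attacks C16 and not the stereocentre, and C18 is untouched. The step needs attack at C16 and not at C17, which the unsubstituted terminal position beside the branched C17 secures, and it needs the primary TBS ether to survive the base and the brief mild acid. C15 and C14 are left at the CH2 and C=O level so that both can be set afterwards under control of C17 (steps 7 and 15).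

Step 7
Reactants: 10 (5R)-5-[(2S)-1-(TBS-oxy)propan-2-yl]oxolan-2-one
Product: 12 (3S,5R)-3-hydroxy-5-[(2S)-1-(TBS-oxy)propan-2-yl]oxolan-2-one, via sodium lactone enolate 11 (not isolated)
Conditions: NaHMDS, THF, −78 °C; then 2-(phenylsulfonyl)-3-phenyloxaziridine, −78 °C; AcOH
Reagents that add atoms: 2-(phenylsulfonyl)-3-phenyloxaziridine, O=S(=O)(c1ccccc1)N1OC1c1ccccc1
Why: Enolate hydroxylation with the N-sulfonyloxaziridine should occur on the face anti to the branched C17 substituent, which sets C15 trans to C17.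

Step 8
Reactants: 12 (3S,5R)-3-hydroxy-5-[(2S)-1-(TBS-oxy)propan-2-yl]oxolan-2-one
Product: 13 (3S,5R)-3-methoxy-5-[(2S)-1-(TBS-oxy)propan-2-yl]oxolan-2-one
Conditions: MeI, Ag2O, 4 Å MS, Et2O, rt, dark
Reagents that add atoms: iodomethane, CI
Why: Silver-oxide-mediated O-methylation etherifies the α-hydroxy lactone without a base strong enough to epimerise C15 or open the lactone.

Step 9
Reactants: 14 prop-2-yn-1-ol
Product: 16 (2Z)-3-iodo-2-methylprop-2-en-1-ol, via vinylmagnesium alkoxide 15 (not isolated)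
Conditions: MeMgBr (2.5 equiv), CuI (10 mol%), THF, −10 °C to rt; then I2, −10 °C; 1 M HCl
Reagents that add atoms: methylmagnesium bromide, C[Mg]Br; iodine, II
Why: Copper-catalysed anti-carbomagnesiation of the propargylic alkoxide places methyl on C12 and magnesium on C13 in a five-membered chelate, and iodinolysis with retention gives the (Z)-iodide that fixes the C12=C13 geometry.

Step 10
Reactants: 16 (2Z)-3-iodo-2-methylprop-2-en-1-ol
Product: 17 (2Z)-3-iodo-2-methylprop-2-enal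
Conditions: MnO2, CH2Cl2, rt; used at once
Reagents that add atoms: none
Why: Allylic oxidation with MnO2 is neutral and should preserve the (Z) geometry of the enal.

Step 11
Reactants: 17 (2Z)-3-iodo-2-methylprop-2-enal; 18 allenylboronic acid pinacol ester
Product: 19 (1Z,3R)-1-iodo-2-methylhex-1-en-5-yn-3-ol
Conditions: (R)-TRIP (5 mol%), 4 Å MS, toluene, 0 °C; aqueous work-up
Reagents that add atoms: none
Why: Chiral-phosphoric-acid-catalysed propargylation: the allenylboronate adds through a closed six-membered SE2' transition state organised by the acid, which sets C11 under catalyst control.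

Step 12
Reactants: 19 (1Z,3R)-1-iodo-2-methylhex-1-en-5-yn-3-ol
Product: 20 (1Z,3R)-1-iodo-2-methyl-3-(TBS-oxy)hex-1-en-5-yne
Conditions: TBSCl, imidazole, DMF, rt
Reagents that add atoms: tert-butyl(chloro)dimethylsilane, CC(C)(C)[Si](C)(C)Cl
Why: Silyl ether formation protects the C11 hydroxyl for the organolithium and Lewis acid steps that follow.

Step 13
Reactants: 20 (1Z,3R)-1-iodo-2-methyl-3-(TBS-oxy)hex-1-en-5-yne
Product: 22 (1Z,3R)-1-iodo-2-methyl-3-(TBS-oxy)-6-(trimethylsilyl)hex-1-en-5-yne, via lithium acetylide 21 (not isolated)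
Conditions: LiHMDS, THF, −78 °C; TMSCl, −78 to 0 °C
Reagents that add atoms: chlorotrimethylsilane, C[Si](C)(C)Cl
Why: Deprotonation and C-silylation of the terminal alkyne mask the acidic C–H before the iodine–lithium exchange, and the amide base does not touch the vinyl iodide.

Step 14
Reactants: 22 (1Z,3R)-1-iodo-2-methyl-3-(TBS-oxy)-6-(trimethylsilyl)hex-1-en-5-yne; 13 (3S,5R)-3-methoxy-5-[(2S)-1-(TBS-oxy)propan-2-yl]oxolan-2-one
Product: 24 (3S,5R)-3-methoxy-2-[(1Z,3R)-2-methyl-3-(TBS-oxy)-6-(trimethylsilyl)hex-1-en-5-yn-1-yl]-5-[(2S)-1-(TBS-oxy)propan-2-yl]oxolan-2-ol (both C14 epimers), via (Z)-vinyllithium 23 (not isolated)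
Conditions: 22, t-BuLi (2 equiv), Et2O, −78 °C; then 13, −78 °C; AcOH
Reagents that add atoms: none
Why: Iodine–lithium exchange with retention gives the (Z)-vinyllithium, which adds once to the lactone carbonyl C14 because the tetrahedral lithium alkoxide is stable at −78 °C, and ether at low temperature suppresses 1,4 oxygen-to-carbon silyl migration.

Step 15
Reactants: 24 (3S,5R)-3-methoxy-2-[(1Z,3R)-2-methyl-3-(TBS-oxy)-6-(trimethylsilyl)hex-1-en-5-yn-1-yl]-5-[(2S)-1-(TBS-oxy)propan-2-yl]oxolan-2-ol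
Product: 26 (2R,3S,5R)-3-methoxy-2-[(1Z,3R)-2-methyl-3-(TBS-oxy)-6-(trimethylsilyl)hex-1-en-5-yn-1-yl]-5-[(2S)-1-(TBS-oxy)propan-2-yl]oxolane, via oxocarbenium ion 25 (not isolated)
Conditions: Et3SiH, BF3·OEt2, CH2Cl2, −78 to −40 °C
Reagents that add atoms: none
Why: Ionic reduction of the lactol: BF3 ionises it to oxocarbenium ion 25 and the silane should deliver hydride to C14 by inside attack on the envelope, cis to the C15 methoxy group and trans to the C17 substituent (as in the reduction of 2-alkoxy furanose hemiketals to β-C-glycosides), which sets C14 with the 14,17-cis and 14,15-trans relationships.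

Step 16
Reactants: 26 (2R,3S,5R)-3-methoxy-2-[(1Z,3R)-2-methyl-3-(TBS-oxy)-6-(trimethylsilyl)hex-1-en-5-yn-1-yl]-5-[(2S)-1-(TBS-oxy)propan-2-yl]oxolane
Product: 27 (2R,3S,5R)-3-methoxy-2-[(1Z,3R)-2-methyl-3-(TBS-oxy)hex-1-en-5-yn-1-yl]-5-[(2S)-1-(TBS-oxy)propan-2-yl]oxolane
Conditions: K2CO3, MeOH, rt
Reagents that add atoms: none
Why: Methanolysis cleaves the alkynyl C–Si bond selectively and leaves both silyl ethers in place.

Step 17
Reactants: 27 (2R,3S,5R)-3-methoxy-2-[(1Z,3R)-2-methyl-3-(TBS-oxy)hex-1-en-5-yn-1-yl]-5-[(2S)-1-(TBS-oxy)propan-2-yl]oxolane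
Product: 28 (2S)-2-{(2R,4S,5R)-4-methoxy-5-[(1Z,3R)-2-methyl-3-(TBS-oxy)hex-1-en-5-yn-1-yl]oxolan-2-yl}propan-1-ol
Conditions: HF·pyridine, pyridine, THF, 0 °C
Reagents that add atoms: none
Why: Buffered HF·pyridine should cleave the unhindered primary TBS ether at C19 much faster than the hindered secondary allylic one at C11.

Step 18
Reactants: 14 prop-2-yn-1-ol
Product: 30 (2E)-3-iodo-2-methylprop-2-en-1-ol, via vinylalane 29 (not isolated)
Conditions: AlMe3, Cp2ZrCl2 (cat.), CH2Cl2, 0 °C to rt; then I2, THF, −30 °C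
Reagents that add atoms: trimethylaluminium, C[Al](C)C; iodine, II
Why: Zirconium-catalysed syn-carboalumination places methyl on the internal carbon, and iodinolysis with retention gives the (E)-iodide that fixes the C6=C7 geometry.

Step 19
Reactants: 30 (2E)-3-iodo-2-methylprop-2-en-1-ol
Product: 31 (2E)-3-iodo-2-methylprop-2-enal
Conditions: MnO2, CH2Cl2, rt
Reagents that add atoms: none
Why: Allylic oxidation with MnO2 gives the enal without touching the vinyl iodide.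

Step 20
Reactants: 32 (4R)-4-benzyl-3-propanoyl-1,3-oxazolidin-2-one; 31 (2E)-3-iodo-2-methylprop-2-enal
Product: 34 (4R)-4-benzyl-3-[(2R,3R,4E)-3-hydroxy-5-iodo-2,4-dimethylpent-4-enoyl]-1,3-oxazolidin-2-one, via (Z)-boron enolate 33 (not isolated)
Conditions: Bu2BOTf, Et3N, CH2Cl2, −78 to 0 °C; 31, −78 to 0 °C; pH 7 buffer, MeOH, H2O2
Reagents that add atoms: none
Why: Evans syn-aldol reaction: the (Z)-boron enolate reacts through a Zimmerman–Traxler chair whose face is fixed by the (R)-benzyl auxiliary, which sets C4 (and the transient C5 carbinol) as the (2R,3R)-syn adduct.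

Step 21
Reactants: 34 (4R)-4-benzyl-3-[(2R,3R,4E)-3-hydroxy-5-iodo-2,4-dimethylpent-4-enoyl]-1,3-oxazolidin-2-one
Product: 35 (2R,3R,4E)-3-hydroxy-5-iodo-N-methoxy-N,2,4-trimethylpent-4-enamide
Conditions: MeNHOMe·HCl, AlMe3, THF, −20 to 0 °C
Reagents that add atoms: N,O-dimethylhydroxylamine hydrochloride, Cl.CNOC
Why: Aluminium-amide transamidation, assisted by the free β-hydroxyl, exchanges the auxiliary for the N-methoxy-N-methylamide (Weinreb amide) without epimerising C4.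

Step 22
Reactants: 35 (2R,3R,4E)-3-hydroxy-5-iodo-N-methoxy-N,2,4-trimethylpent-4-enamide
Product: 36 (2R,3R,4E)-5-iodo-N-methoxy-N,2,4-trimethyl-3-(TES-oxy)pent-4-enamide
Conditions: TESCl, imidazole, CH2Cl2, 0 °C
Reagents that add atoms: chlorotriethylsilane, CC[Si](CC)(CC)Cl
Why: Silyl ether formation masks the C5 hydroxyl as a TES ether that can later be removed in the presence of the C11 TBS ether.

Step 23
Reactants: 36 (2R,3R,4E)-5-iodo-N-methoxy-N,2,4-trimethyl-3-(TES-oxy)pent-4-enamide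
Product: 37 (2R,3R,4E)-5-iodo-2,4-dimethyl-3-(TES-oxy)pent-4-enal
Conditions: DIBAL-H, THF, −78 °C; aq. potassium sodium tartrate
Reagents that add atoms: none
Why: Reduction of the Weinreb amide stops at the aldehyde through the chelated tetrahedral intermediate.

Step 24
Reactants: 38 ethyl 2-[bis(2,2,2-trifluoroethoxy)phosphoryl]propanoate; 37 (2R,3R,4E)-5-iodo-2,4-dimethyl-3-(TES-oxy)pent-4-enal
Product: 40 ethyl (2Z,4S,5R,6E)-7-iodo-2,4,6-trimethyl-5-(TES-oxy)hepta-2,6-dienoate, via potassium phosphonate carbanion 39 (not isolated)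
Conditions: 38, KHMDS, 18-crown-6, THF, −78 °C; then 37
Reagents that add atoms: none
Why: Still–Gennari olefination: the trifluoroethyl phosphonate eliminates rapidly from the kinetically formed adduct under dissociating conditions and should give the (Z)-2-methyl-enoate that fixes the C2=C3 geometry.

Step 25
Reactants: 28 (2S)-2-{(2R,4S,5R)-4-methoxy-5-[(1Z,3R)-2-methyl-3-(TBS-oxy)hex-1-en-5-yn-1-yl]oxolan-2-yl}propan-1-ol; 40 ethyl (2Z,4S,5R,6E)-7-iodo-2,4,6-trimethyl-5-(TES-oxy)hepta-2,6-dienoate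
Product: 41 ethyl (2Z,4S,5R,6E,11R,12Z,14R,15S,17R,18S)-14,17-epoxy-19-hydroxy-15-methoxy-2,4,6,12,18-pentamethyl-11-(TBS-oxy)-5-(TES-oxy)nonadeca-2,6,12-trien-8-ynoate
Conditions: Pd(PPh3)4 (5 mol%), CuI (10 mol%), Et3N, THF, rt, degassed
Reagents that add atoms: none
Why: Sonogashira coupling joins the terminal alkyne C8 to the vinyl iodide C7 with retention of the (6E) geometry and tolerates the free alcohol, the ester and the silyl ethers.

Step 26
Reactants: 41 ethyl (2Z,4S,5R,6E,11R,12Z,14R,15S,17R,18S)-14,17-epoxy-19-hydroxy-15-methoxy-2,4,6,12,18-pentamethyl-11-(TBS-oxy)-5-(TES-oxy)nonadeca-2,6,12-trien-8-ynoate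
Product: 42 ethyl (2Z,4S,5R,6E,8Z,11R,12Z,14R,15S,17R,18S)-14,17-epoxy-19-hydroxy-15-methoxy-2,4,6,12,18-pentamethyl-11-(TBS-oxy)-5-(TES-oxy)nonadeca-2,6,8,12-tetraenoate
Conditions: Zn(Cu/Ag), MeOH/H2O (1:1), rt
Reagents that add atoms: none
Why: The activated zinc couple reduces only the alkyne conjugated to the C6=C7 alkene, by cis delivery of two hydrogens, and should give the (8Z) alkene without over-reduction.

Step 27
Reactants: 42 ethyl (2Z,4S,5R,6E,8Z,11R,12Z,14R,15S,17R,18S)-14,17-epoxy-19-hydroxy-15-methoxy-2,4,6,12,18-pentamethyl-11-(TBS-oxy)-5-(TES-oxy)nonadeca-2,6,8,12-tetraenoate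
Product: 43 ethyl (2Z,4S,5R,6E,8Z,11R,12Z,14R,15S,17R,18R)-14,17-epoxy-15-methoxy-2,4,6,12,18-pentamethyl-19-oxo-11-(TBS-oxy)-5-(TES-oxy)nonadeca-2,6,8,12-tetraenoate
Conditions: DMP, NaHCO3, CH2Cl2, 0 °C; used at once
Reagents that add atoms: none
Why: Buffered hypervalent-iodine oxidation gives the C19 aldehyde under conditions mild enough to keep the C18 centre and the diene intact.

Step 28
Reactants: 44 (2E)-but-2-en-1-ol
Product: 45 [(2R,3R)-3-methyloxiran-2-yl]methanol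
Conditions: Ti(OiPr)4 (10 mol%), D-(−)-diethyl tartrate, t-BuOOH, 4 Å MS, CH2Cl2, −20 °C
Reagents that add atoms: tert-butyl hydroperoxide, CC(C)(C)OO
Why: Sharpless asymmetric epoxidation with the D-tartrate delivers oxygen to the face of the (E)-allylic alcohol that sets C22 and C23 as (2R,3R).

Step 29
Reactants: 45 [(2R,3R)-3-methyloxiran-2-yl]methanol
Product: 46 (2S,3R)-3-methyloxirane-2-carbaldehyde
Conditions: TEMPO (cat.), PhI(OAc)2, CH2Cl2, rt; solution used directly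
Reagents that add atoms: none
Why: Nitroxyl-catalysed oxidation gives the volatile epoxy aldehyde without opening the oxirane or epimerising C22.

Step 30
Reactants: 46 (2S,3R)-3-methyloxirane-2-carbaldehyde
Product: 47 (2R,3R)-2-[(E)-2-iodoethenyl]-3-methyloxirane
Conditions: CrCl2, CHI3, THF, 0 °C
Reagents that add atoms: iodoform, IC(I)I
Why: Takai olefination with the geminal dichromium reagent from iodoform should give the (E)-vinyl iodide that fixes the C20=C21 geometry.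

Step 31
Reactants: 43 ethyl (2Z,4S,5R,6E,8Z,11R,12Z,14R,15S,17R,18R)-14,17-epoxy-15-methoxy-2,4,6,12,18-pentamethyl-19-oxo-11-(TBS-oxy)-5-(TES-oxy)nonadeca-2,6,8,12-tetraenoate; 47 (2R,3R)-2-[(E)-2-iodoethenyl]-3-methyloxirane
Product: 48 ethyl (2Z,4S,5R,6E,8Z,11R,12Z,14R,15S,17R,18S,19R,20E,22R,23R)-14,17:22,23-diepoxy-19-hydroxy-15-methoxy-2,4,6,12,18-pentamethyl-11-(TBS-oxy)-5-(TES-oxy)tetracosa-2,6,8,12,20-pentaenoate
Conditions: CrCl2, NiCl2 (cat.), DMSO, rt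
Reagents that add atoms: none
Why: Nozaki–Hiyama–Kishi reaction: the alkenylchromium species adds chemoselectively to the aldehyde, and Felkin–Anh control by C18 together with 1,3-anti induction by the C17 ring oxygen (reinforcing in this anti α-methyl β-alkoxy aldehyde) should set C19 as (R).

Step 32
Reactants: 48 ethyl (2Z,4S,5R,6E,8Z,11R,12Z,14R,15S,17R,18S,19R,20E,22R,23R)-14,17:22,23-diepoxy-19-hydroxy-15-methoxy-2,4,6,12,18-pentamethyl-11-(TBS-oxy)-5-(TES-oxy)tetracosa-2,6,8,12,20-pentaenoate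
Product: 49 (2Z,4S,5R,6E,8Z,11R,12Z,14R,15S,17R,18S,19R,20E,22R,23R)-14,17:22,23-diepoxy-19-hydroxy-15-methoxy-2,4,6,12,18-pentamethyl-11-(TBS-oxy)-5-(TES-oxy)tetracosa-2,6,8,12,20-pentaenoic acid
Conditions: LiOH, THF/MeOH/H2O, rt; then aq. NaH2PO4 at 0 °C
Reagents that add atoms: lithium hydroxide, [Li+].[OH-]
Why: Saponification of the ethyl ester at room temperature should spare the silyl ethers and the oxirane, and a buffered work-up avoids acid at the vinyl oxirane.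

Step 33
Reactants: 49 (2Z,4S,5R,6E,8Z,11R,12Z,14R,15S,17R,18S,19R,20E,22R,23R)-14,17:22,23-diepoxy-19-hydroxy-15-methoxy-2,4,6,12,18-pentamethyl-11-(TBS-oxy)-5-(TES-oxy)tetracosa-2,6,8,12,20-pentaenoic acid
Product: 51 (2Z,4S,5R,6E,8Z,11R,12Z,14R,15S,17R,18R,19R,20E,22R,23R)-14,17:22,23-diepoxy-15-methoxy-2,4,6,12,18-pentamethyl-11-(TBS-oxy)-5-(TES-oxy)tetracosa-2,6,8,12,20-pentaen-19-olide, via mixed anhydride 50 (not isolated)
Conditions: 2,4,6-trichlorobenzoyl chloride, Et3N, THF, rt; then slow addition to DMAP, toluene, rt, high dilution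
Reagents that add atoms: none
Why: Yamaguchi macrolactonisation: the mixed anhydride transfers the acyl group via DMAP to the only free hydroxyl (C19) under high dilution, which closes the 20-membered lactone.

Step 34
Reactants: 51 (2Z,4S,5R,6E,8Z,11R,12Z,14R,15S,17R,18R,19R,20E,22R,23R)-14,17:22,23-diepoxy-15-methoxy-2,4,6,12,18-pentamethyl-11-(TBS-oxy)-5-(TES-oxy)tetracosa-2,6,8,12,20-pentaen-19-olide
Product: 52 (2Z,4S,5R,6E,8Z,11R,12Z,14R,15S,17R,18R,19R,20E,22R,23R)-14,17:22,23-diepoxy-5-hydroxy-15-methoxy-2,4,6,12,18-pentamethyl-11-(TBS-oxy)tetracosa-2,6,8,12,20-pentaen-19-olide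
Conditions: HF·pyridine, pyridine, THF, 0 °C; used at once
Reagents that add atoms: none
Why: The TES ether should be cleaved by buffered HF·pyridine well before the TBS ether, which frees only the C5 hydroxyl.

Step 35
Reactants: 52 (2Z,4S,5R,6E,8Z,11R,12Z,14R,15S,17R,18R,19R,20E,22R,23R)-14,17:22,23-diepoxy-5-hydroxy-15-methoxy-2,4,6,12,18-pentamethyl-11-(TBS-oxy)tetracosa-2,6,8,12,20-pentaen-19-olide
Product: 53 (2Z,4S,6E,8Z,11R,12Z,14R,15S,17R,18R,19R,20E,22R,23R)-14,17:22,23-diepoxy-15-methoxy-2,4,6,12,18-pentamethyl-5-oxo-11-(TBS-oxy)tetracosa-2,6,8,12,20-pentaen-19-olide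
Conditions: DMP, NaHCO3, CH2Cl2, 0 °C
Reagents that add atoms: none
Why: Buffered hypervalent-iodine oxidation forms the C5 dienone without base, so the now doubly activated C4 centre should not epimerise.

Step 36
Reactants: 53 (2Z,4S,6E,8Z,11R,12Z,14R,15S,17R,18R,19R,20E,22R,23R)-14,17:22,23-diepoxy-15-methoxy-2,4,6,12,18-pentamethyl-5-oxo-11-(TBS-oxy)tetracosa-2,6,8,12,20-pentaen-19-olide
Product: 54 CNP0117824.1, (2Z,4S,6E,8Z,11R,12Z,14R,15S,17R,18R,19R,20E,22R,23R)-14,17:22,23-diepoxy-11-hydroxy-15-methoxy-2,4,6,12,18-pentamethyl-5-oxotetracosa-2,6,8,12,20-pentaen-19-olide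
Conditions: TBAF, AcOH (1:1), THF, 0 °C to rt
Reagents that add atoms: none
Why: Acetic-acid-buffered fluoride desilylation should free the C11 hydroxyl under near-neutral conditions that spare the vinyl oxirane, the lactone and the C4 centre.

Compound list
1 | methyl (2S)-3-hydroxy-2-methylpropanoate | COC(=O)[C@@H](C)CO | starting material
2 | methyl (2S)-2-methyl-3-(TBS-oxy)propanoate | COC(=O)[C@@H](C)CO[Si](C)(C)C(C)(C)C | intermediate
3 | (2S)-2-methyl-3-(TBS-oxy)propanal | O=C[C@@H](C)CO[Si](C)(C)C(C)(C)C | intermediate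
4 | (2R)-2-methylbut-3-en-1-yl TBS ether | C=C[C@@H](C)CO[Si](C)(C)C(C)(C)C | intermediate
5 | (2S)-2-[(2RS)-oxiran-2-yl]propyl TBS ether (both C17 epimers) | CC(C)(C)[Si](C)(C)OC[C@H](C)C1CO1 | intermediate
6 | (2S)-2-[(2S)-oxiran-2-yl]propyl TBS ether | CC(C)(C)[Si](C)(C)OC[C@H](C)[C@H]1CO1 | intermediate
7 | acetic acid | CC(=O)O | starting material
8 | dilithioacetate, dilithium ethene-1,1-diolate (not isolated) | [Li+].[Li+].[O-]C([O-])=C | intermediate
9 | dilithium (4R,5S)-5-methyl-4-oxido-6-(TBS-oxy)hexanoate (not isolated) | [Li+].[Li+].[O-]C(=O)CC[C@@H]([O-])[C@@H](C)CO[Si](C)(C)C(C)(C)C | intermediate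
10 | (5R)-5-[(2S)-1-(TBS-oxy)propan-2-yl]oxolan-2-one | CC(C)(C)[Si](C)(C)OC[C@H](C)[C@H]1CCC(=O)O1 | intermediate
11 | sodium enolate of lactone 10 (not isolated) | [Na+].CC(C)(C)[Si](C)(C)OC[C@H](C)[C@H]1CC=C([O-])O1 | intermediate
12 | (3S,5R)-3-hydroxy-5-[(2S)-1-(TBS-oxy)propan-2-yl]oxolan-2-one | CC(C)(C)[Si](C)(C)OC[C@H](C)[C@H]1C[C@H](O)C(=O)O1 | intermediate
13 | (3S,5R)-3-methoxy-5-[(2S)-1-(TBS-oxy)propan-2-yl]oxolan-2-one | CC(C)(C)[Si](C)(C)OC[C@H](C)[C@H]1C[C@H](OC)C(=O)O1 | intermediate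
14 | prop-2-yn-1-ol | C#CCO | starting material
15 | bromomagnesium (2Z)-3-(bromomagnesio)-2-methylprop-2-en-1-olate (not isolated) | Br[Mg]OC/C(C)=C\[Mg]Br | intermediate
16 | (2Z)-3-iodo-2-methylprop-2-en-1-ol | OC/C(C)=C\I | intermediate
17 | (2Z)-3-iodo-2-methylprop-2-enal | O=C/C(C)=C\I | intermediate
18 | allenylboronic acid pinacol ester, 4,4,5,5-tetramethyl-2-(propa-1,2-dien-1-yl)-1,3,2-dioxaborolane | C=C=CB1OC(C)(C)C(C)(C)O1 | starting material
19 | (1Z,3R)-1-iodo-2-methylhex-1-en-5-yn-3-ol | C#CC[C@@H](O)/C(C)=C\I | intermediate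
20 | (1Z,3R)-1-iodo-2-methyl-3-(TBS-oxy)hex-1-en-5-yne | C#CC[C@@H](O[Si](C)(C)C(C)(C)C)/C(C)=C\I | intermediate
21 | lithium acetylide of 20 (not isolated) | [Li]C#CC[C@@H](O[Si](C)(C)C(C)(C)C)/C(C)=C\I | intermediate
22 | (1Z,3R)-1-iodo-2-methyl-3-(TBS-oxy)-6-(trimethylsilyl)hex-1-en-5-yne | C[Si](C)(C)C#CC[C@@H](O[Si](C)(C)C(C)(C)C)/C(C)=C\I | intermediate
23 | (1Z,3R)-2-methyl-3-(TBS-oxy)-6-(trimethylsilyl)hex-1-en-5-yn-1-yllithium (not isolated) | [Li]/C=C(/C)[C@H](O[Si](C)(C)C(C)(C)C)CC#C[Si](C)(C)C | intermediate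
24 | (3S,5R)-3-methoxy-2-[(1Z,3R)-2-methyl-3-(TBS-oxy)-6-(trimethylsilyl)hex-1-en-5-yn-1-yl]-5-[(2S)-1-(TBS-oxy)propan-2-yl]oxolan-2-ol (both C14 epimers) | CO[C@H]1C[C@@H](OC1(O)/C=C(/C)[C@H](O[Si](C)(C)C(C)(C)C)CC#C[Si](C)(C)C)[C@@H](C)CO[Si](C)(C)C(C)(C)C | intermediate
25 | oxocarbenium ion from 24, (3S,5R)-3-methoxy-2-alkenyl-4,5-dihydro-3H-furan-1-ium (not isolated) | CO[C@H]1C[C@@H]([O+]=C1/C=C(/C)[C@H](O[Si](C)(C)C(C)(C)C)CC#C[Si](C)(C)C)[C@@H](C)CO[Si](C)(C)C(C)(C)C | intermediate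
26 | (2R,3S,5R)-3-methoxy-2-[(1Z,3R)-2-methyl-3-(TBS-oxy)-6-(trimethylsilyl)hex-1-en-5-yn-1-yl]-5-[(2S)-1-(TBS-oxy)propan-2-yl]oxolane | CO[C@H]1C[C@@H](O[C@@H]1/C=C(/C)[C@H](O[Si](C)(C)C(C)(C)C)CC#C[Si](C)(C)C)[C@@H](C)CO[Si](C)(C)C(C)(C)C | intermediate
27 | (2R,3S,5R)-3-methoxy-2-[(1Z,3R)-2-methyl-3-(TBS-oxy)hex-1-en-5-yn-1-yl]-5-[(2S)-1-(TBS-oxy)propan-2-yl]oxolane | CO[C@H]1C[C@@H](O[C@@H]1/C=C(/C)[C@H](O[Si](C)(C)C(C)(C)C)CC#C)[C@@H](C)CO[Si](C)(C)C(C)(C)C | intermediate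
28 | (2S)-2-{(2R,4S,5R)-4-methoxy-5-[(1Z,3R)-2-methyl-3-(TBS-oxy)hex-1-en-5-yn-1-yl]oxolan-2-yl}propan-1-ol | CO[C@H]1C[C@@H](O[C@@H]1/C=C(/C)[C@H](O[Si](C)(C)C(C)(C)C)CC#C)[C@@H](C)CO | intermediate
29 | dimethylaluminium (2E)-3-(dimethylalumanyl)-2-methylprop-2-en-1-olate (not isolated) | C[Al](C)OC/C(C)=C/[Al](C)C | intermediate
30 | (2E)-3-iodo-2-methylprop-2-en-1-ol | OC/C(C)=C/I | intermediate
31 | (2E)-3-iodo-2-methylprop-2-enal | O=C/C(C)=C/I | intermediate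
32 | (4R)-4-benzyl-3-propanoyl-1,3-oxazolidin-2-one | CCC(=O)N1[C@H](Cc2ccccc2)COC1=O | starting material
33 | (Z)-dibutylboron enolate of 32 (not isolated) | C/C=C(\OB(CCCC)CCCC)N1[C@H](Cc2ccccc2)COC1=O | intermediate
34 | (4R)-4-benzyl-3-[(2R,3R,4E)-3-hydroxy-5-iodo-2,4-dimethylpent-4-enoyl]-1,3-oxazolidin-2-one | O=C(N1[C@H](Cc2ccccc2)COC1=O)[C@H](C)[C@@H](O)/C(C)=C/I | intermediate
35 | (2R,3R,4E)-3-hydroxy-5-iodo-N-methoxy-N,2,4-trimethylpent-4-enamide | CON(C)C(=O)[C@H](C)[C@@H](O)/C(C)=C/I | intermediate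
36 | (2R,3R,4E)-5-iodo-N-methoxy-N,2,4-trimethyl-3-(TES-oxy)pent-4-enamide | CON(C)C(=O)[C@H](C)[C@@H](O[Si](CC)(CC)CC)/C(C)=C/I | intermediate
37 | (2R,3R,4E)-5-iodo-2,4-dimethyl-3-(TES-oxy)pent-4-enal | O=C[C@H](C)[C@@H](O[Si](CC)(CC)CC)/C(C)=C/I | intermediate
38 | ethyl 2-[bis(2,2,2-trifluoroethoxy)phosphoryl]propanoate | CCOC(=O)C(C)P(=O)(OCC(F)(F)F)OCC(F)(F)F | starting material
39 | potassium salt of the carbanion of 38 (not isolated) | [K+].CCOC(=O)[C-](C)P(=O)(OCC(F)(F)F)OCC(F)(F)F | intermediate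
40 | ethyl (2Z,4S,5R,6E)-7-iodo-2,4,6-trimethyl-5-(TES-oxy)hepta-2,6-dienoate | CCOC(=O)/C(C)=C\[C@H](C)[C@@H](O[Si](CC)(CC)CC)/C(C)=C/I | intermediate
41 | ethyl (2Z,4S,5R,6E,11R,12Z,14R,15S,17R,18S)-14,17-epoxy-19-hydroxy-15-methoxy-2,4,6,12,18-pentamethyl-11-(TBS-oxy)-5-(TES-oxy)nonadeca-2,6,12-trien-8-ynoate | CO[C@H]1C[C@@H](O[C@@H]1/C=C(/C)[C@H](O[Si](C)(C)C(C)(C)C)CC#C/C=C(\C)[C@H](O[Si](CC)(CC)CC)[C@@H](C)/C=C(/C)C(=O)OCC)[C@@H](C)CO | intermediate
42 | ethyl (2Z,4S,5R,6E,8Z,11R,12Z,14R,15S,17R,18S)-14,17-epoxy-19-hydroxy-15-methoxy-2,4,6,12,18-pentamethyl-11-(TBS-oxy)-5-(TES-oxy)nonadeca-2,6,8,12-tetraenoate | CO[C@H]1C[C@@H](O[C@@H]1/C=C(/C)[C@H](O[Si](C)(C)C(C)(C)C)C/C=C\C=C(/C)[C@H](O[Si](CC)(CC)CC)[C@@H](C)/C=C(/C)C(=O)OCC)[C@@H](C)CO | intermediate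
43 | ethyl (2Z,4S,5R,6E,8Z,11R,12Z,14R,15S,17R,18R)-14,17-epoxy-15-methoxy-2,4,6,12,18-pentamethyl-19-oxo-11-(TBS-oxy)-5-(TES-oxy)nonadeca-2,6,8,12-tetraenoate | CO[C@H]1C[C@@H](O[C@@H]1/C=C(/C)[C@H](O[Si](C)(C)C(C)(C)C)C/C=C\C=C(/C)[C@H](O[Si](CC)(CC)CC)[C@@H](C)/C=C(/C)C(=O)OCC)[C@@H](C)C=O | intermediate
44 | (2E)-but-2-en-1-ol | C/C=C/CO | starting material
45 | [(2R,3R)-3-methyloxiran-2-yl]methanol | OC[C@H]1O[C@@H]1C | intermediate
46 | (2S,3R)-3-methyloxirane-2-carbaldehyde | O=C[C@H]1O[C@@H]1C | intermediate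
47 | (2R,3R)-2-[(E)-2-iodoethenyl]-3-methyloxirane | I/C=C/[C@H]1O[C@@H]1C | intermediate
48 | ethyl (2Z,4S,5R,6E,8Z,11R,12Z,14R,15S,17R,18S,19R,20E,22R,23R)-14,17:22,23-diepoxy-19-hydroxy-15-methoxy-2,4,6,12,18-pentamethyl-11-(TBS-oxy)-5-(TES-oxy)tetracosa-2,6,8,12,20-pentaenoate | CO[C@H]1C[C@@H](O[C@@H]1/C=C(/C)[C@H](O[Si](C)(C)C(C)(C)C)C/C=C\C=C(/C)[C@H](O[Si](CC)(CC)CC)[C@@H](C)/C=C(/C)C(=O)OCC)[C@@H](C)[C@H](O)/C=C/[C@H]1O[C@@H]1C | intermediate
49 | (2Z,4S,5R,6E,8Z,11R,12Z,14R,15S,17R,18S,19R,20E,22R,23R)-14,17:22,23-diepoxy-19-hydroxy-15-methoxy-2,4,6,12,18-pentamethyl-11-(TBS-oxy)-5-(TES-oxy)tetracosa-2,6,8,12,20-pentaenoic acid | CO[C@H]1C[C@@H](O[C@@H]1/C=C(/C)[C@H](O[Si](C)(C)C(C)(C)C)C/C=C\C=C(/C)[C@H](O[Si](CC)(CC)CC)[C@@H](C)/C=C(/C)C(=O)O)[C@@H](C)[C@H](O)/C=C/[C@H]1O[C@@H]1C | intermediate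
50 | mixed anhydride of 49 with 2,4,6-trichlorobenzoic acid (not isolated) | CO[C@H]1C[C@@H](O[C@@H]1/C=C(/C)[C@H](O[Si](C)(C)C(C)(C)C)C/C=C\C=C(/C)[C@H](O[Si](CC)(CC)CC)[C@@H](C)/C=C(/C)C(=O)OC(=O)c1c(Cl)cc(Cl)cc1Cl)[C@@H](C)[C@H](O)/C=C/[C@H]1O[C@@H]1C | intermediate
51 | (2Z,4S,5R,6E,8Z,11R,12Z,14R,15S,17R,18R,19R,20E,22R,23R)-14,17:22,23-diepoxy-15-methoxy-2,4,6,12,18-pentamethyl-11-(TBS-oxy)-5-(TES-oxy)tetracosa-2,6,8,12,20-pentaen-19-olide | CO[C@H]1C[C@H]2O[C@@H]1/C=C(/C)[C@H](O[Si](C)(C)C(C)(C)C)C/C=C\C=C(/C)[C@H](O[Si](CC)(CC)CC)[C@@H](C)/C=C(/C)C(=O)O[C@H](/C=C/[C@H]1O[C@@H]1C)[C@@H]2C | intermediate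
52 | (2Z,4S,5R,6E,8Z,11R,12Z,14R,15S,17R,18R,19R,20E,22R,23R)-14,17:22,23-diepoxy-5-hydroxy-15-methoxy-2,4,6,12,18-pentamethyl-11-(TBS-oxy)tetracosa-2,6,8,12,20-pentaen-19-olide | CO[C@H]1C[C@H]2O[C@@H]1/C=C(/C)[C@H](O[Si](C)(C)C(C)(C)C)C/C=C\C=C(/C)[C@H](O)[C@@H](C)/C=C(/C)C(=O)O[C@H](/C=C/[C@H]1O[C@@H]1C)[C@@H]2C | intermediate
53 | (2Z,4S,6E,8Z,11R,12Z,14R,15S,17R,18R,19R,20E,22R,23R)-14,17:22,23-diepoxy-15-methoxy-2,4,6,12,18-pentamethyl-5-oxo-11-(TBS-oxy)tetracosa-2,6,8,12,20-pentaen-19-olide | CO[C@H]1C[C@H]2O[C@@H]1/C=C(/C)[C@H](O[Si](C)(C)C(C)(C)C)C/C=C\C=C(/C)C(=O)[C@@H](C)/C=C(/C)C(=O)O[C@H](/C=C/[C@H]1O[C@@H]1C)[C@@H]2C | intermediate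
54 | CNP0117824.1, (2Z,4S,6E,8Z,11R,12Z,14R,15S,17R,18R,19R,20E,22R,23R)-14,17:22,23-diepoxy-11-hydroxy-15-methoxy-2,4,6,12,18-pentamethyl-5-oxotetracosa-2,6,8,12,20-pentaen-19-olide | CO[C@H]1C[C@H]2O[C@@H]1/C=C(/C)[C@H](O)C/C=C\C=C(/C)C(=O)[C@@H](C)/C=C(/C)C(=O)O[C@H](/C=C/[C@H]1O[C@@H]1C)[C@@H]2C | target

Total step count: 36
Longest linear sequence: 21 steps (steps 1–8, 14–17, 25–27 and 31–36)

Steps most likely to fail

1. Step 15. What may go wrong: rotation about C12–C13 in the allyl-cation form of the conjugated oxocarbenium ion (loss of the 12Z geometry), 1,4-delivery of hydride, or weak facial discrimination at C14. Fallback (sets out from 13, returns at 27): the alkenyl group is built after the ring carbon C14 is set. Ethynylmagnesium bromide adds to lactone 13 to give the 2-ethynyl lactol F1. Et3SiH and BF3·OEt2 reduce it through an alkynyl oxocarbenium ion, which cannot isomerise, to the (2R,3S,5R)-2-ethynyl oxolane F2. Semihydrogenation (H2, Pd/CaCO3/Pb(OAc)2, quinoline) gives the 2-ethenyl oxolane F3. Ozonolysis (O3, then PPh3) gives the C13 aldehyde F4. Still–Gennari olefination with 38 (KHMDS, 18-crown-6) gives the (Z)-2-methyl-enoate F5. DIBAL-H gives the (Z)-allylic alcohol F6 and MnO2 the (Z)-enal F7. Propargylation with 18 and (R)-TRIP gives the (11R)-homopropargylic alcohol F8, and TBSCl with imidazole returns 27.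

2. Step 31. What may go wrong: weak facial discrimination at the C19 aldehyde by the alkenylchromium reagent, which would give both C19 epimers. Fallback (sets out from 48 as its epimer mixture, returns at 48): C19 is set by reagent control. DMP oxidation of the mixture gives the C19 enone F9, and Corey–Bakshi–Shibata reduction with the (R)-methyl oxazaborolidine and catecholborane (the alkenyl group acting as the large substituent) returns (19R)-48.

3. Step 33. What may go wrong: Z-to-E isomerisation of the 2-methyl-enoyl unit through reversible conjugate addition of DMAP to the activated acyl species, and oligomerisation. Fallback (sets out from 48, returns at 51): the alcohol is activated instead of the acid. Mitsunobu esterification of 48 with 4-nitrobenzoic acid (PPh3, DIAD) inverts C19 and gives the (19S)-4-nitrobenzoate F10. LiOH cleaves both esters to the (19S)-seco acid F11. Mitsunobu macrolactonisation (PPh3, DIAD, toluene, high dilution) closes the ring with a second inversion at C19 and gives 51.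

Further compounds
F1 | step 15 | (3S,5R)-2-ethynyl-3-methoxy-5-[(2S)-1-(TBS-oxy)propan-2-yl]oxolan-2-ol (both C14 epimers) | CO[C@H]1C[C@@H](OC1(O)C#C)[C@@H](C)CO[Si](C)(C)C(C)(C)C
F2 | step 15 | (2R,3S,5R)-2-ethynyl-3-methoxy-5-[(2S)-1-(TBS-oxy)propan-2-yl]oxolane | CO[C@H]1C[C@@H](O[C@@H]1C#C)[C@@H](C)CO[Si](C)(C)C(C)(C)C
F3 | step 15 | (2R,3S,5R)-2-ethenyl-3-methoxy-5-[(2S)-1-(TBS-oxy)propan-2-yl]oxolane | CO[C@H]1C[C@@H](O[C@@H]1C=C)[C@@H](C)CO[Si](C)(C)C(C)(C)C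
F4 | step 15 | (2S,3S,5R)-3-methoxy-5-[(2S)-1-(TBS-oxy)propan-2-yl]oxolane-2-carbaldehyde | CO[C@H]1C[C@@H](O[C@@H]1C=O)[C@@H](C)CO[Si](C)(C)C(C)(C)C
F5 | step 15 | ethyl (2Z)-3-{(2R,3S,5R)-3-methoxy-5-[(2S)-1-(TBS-oxy)propan-2-yl]oxolan-2-yl}-2-methylprop-2-enoate | CO[C@H]1C[C@@H](O[C@@H]1/C=C(/C)C(=O)OCC)[C@@H](C)CO[Si](C)(C)C(C)(C)C
F6 | step 15 | (2Z)-3-{(2R,3S,5R)-3-methoxy-5-[(2S)-1-(TBS-oxy)propan-2-yl]oxolan-2-yl}-2-methylprop-2-en-1-ol | CO[C@H]1C[C@@H](O[C@@H]1/C=C(/C)CO)[C@@H](C)CO[Si](C)(C)C(C)(C)C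
F7 | step 15 | (2Z)-3-{(2R,3S,5R)-3-methoxy-5-[(2S)-1-(TBS-oxy)propan-2-yl]oxolan-2-yl}-2-methylprop-2-enal | CO[C@H]1C[C@@H](O[C@@H]1/C=C(/C)C=O)[C@@H](C)CO[Si](C)(C)C(C)(C)C
F8 | step 15 | (1Z,3R)-1-{(2R,3S,5R)-3-methoxy-5-[(2S)-1-(TBS-oxy)propan-2-yl]oxolan-2-yl}-2-methylhex-1-en-5-yn-3-ol | CO[C@H]1C[C@@H](O[C@@H]1/C=C(/C)[C@H](O)CC#C)[C@@H](C)CO[Si](C)(C)C(C)(C)C
F9 | step 31 | ethyl (2Z,4S,5R,6E,8Z,11R,12Z,14R,15S,17R,18R,20E,22R,23R)-14,17:22,23-diepoxy-15-methoxy-2,4,6,12,18-pentamethyl-19-oxo-11-(TBS-oxy)-5-(TES-oxy)tetracosa-2,6,8,12,20-pentaenoate | CO[C@H]1C[C@@H](O[C@@H]1/C=C(/C)[C@H](O[Si](C)(C)C(C)(C)C)C/C=C\C=C(/C)[C@H](O[Si](CC)(CC)CC)[C@@H](C)/C=C(/C)C(=O)OCC)[C@@H](C)C(=O)/C=C/[C@H]1O[C@@H]1C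
F10 | step 33 | ethyl (2Z,4S,5R,6E,8Z,11R,12Z,14R,15S,17R,18R,19S,20E,22R,23R)-14,17:22,23-diepoxy-15-methoxy-2,4,6,12,18-pentamethyl-19-(4-nitrobenzoyloxy)-11-(TBS-oxy)-5-(TES-oxy)tetracosa-2,6,8,12,20-pentaenoate | CO[C@H]1C[C@@H](O[C@@H]1/C=C(/C)[C@H](O[Si](C)(C)C(C)(C)C)C/C=C\C=C(/C)[C@H](O[Si](CC)(CC)CC)[C@@H](C)/C=C(/C)C(=O)OCC)[C@@H](C)[C@@H](OC(=O)c1ccc(cc1)[N+](=O)[O-])/C=C/[C@H]1O[C@@H]1C
F11 | step 33 | (2Z,4S,5R,6E,8Z,11R,12Z,14R,15S,17R,18S,19S,20E,22R,23R)-14,17:22,23-diepoxy-19-hydroxy-15-methoxy-2,4,6,12,18-pentamethyl-11-(TBS-oxy)-5-(TES-oxy)tetracosa-2,6,8,12,20-pentaenoic acid | CO[C@H]1C[C@@H](O[C@@H]1/C=C(/C)[C@H](O[Si](C)(C)C(C)(C)C)C/C=C\C=C(/C)[C@H](O[Si](CC)(CC)CC)[C@@H](C)/C=C(/C)C(=O)O)[C@@H](C)[C@@H](O)/C=C/[C@H]1O[C@@H]1C
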